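**Plan**

- Retrosynthesis: after debenzylation the C4–C8' interflavan bond is cut, which gives two copies of one 2,3-cis flavan unit: flavan-3,4-diol 12 (C4 electrophile) and flavan-3-ol 13 (12 without its 4-OH). Diol 12 is cut at O1–C2 to a cis-epoxy carbinol, and this at C3–C4 to an aryl aldehyde and phenylacetylene.
- Forward: C4–C3 by alkynylation of a phloroglucinaldehyde ether, Z-alkene, cis-epoxide, ring C closed by the O1–C2 bond, half of 12 reduced at C4, the halves joined C4 to C8', hydrogenolysis last.
- Enabling feature: O1 is one of the two equivalent ortho oxygens of the phloroglucinol ring A, and C2 is a benzylic carbon (phenyl) remote from the C4 carbinol. A C2–C3 cis-epoxide is therefore opened by O1 at C2 in the 6-endo mode; this one closure fixes C2 and C3 of both halves (four of five stereocentres).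
- The 4-OH is the helper: it relays chirality to the epoxide, steers the opening away from C3, and is later lost as leaving group (upper unit) or replaced by hydride (lower unit).
- Stereochemistry: C4 carbinol from catalytic asymmetric alkynylation; C3/C2 from hydroxyl-directed epoxidation under A(1,3) control; inversion at C2 in the ring closure gives the (2R,3R) cis units; C4 (R) of the dimer is set in the coupling by attack anti to the 3-OH.

Key step: step 6

Assumption: the facial sense of BINOL–Ti alkynylzinc addition known for simple aromatic aldehydes is taken to hold for aldehyde 5, so that (R)-BINOL should give the R carbinol (R here because the trioxygenated aryl group outranks the alkynyl group).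

**Route**

Step 1
Reactants: 1 2,4,6-trihydroxybenzaldehyde; 2 benzyl bromide
Product: 3 2,4-bis(benzyloxy)-6-hydroxybenzaldehyde
Conditions: BnBr (2.1 equiv), K2CO3 (2.1 equiv), DMF, 0 °C to rt
Reagents that add atoms: benzyl bromide (2), BrCc1ccccc1
Why: Williamson etherification, in which the 4-OH and one ortho OH are benzylated while the last ortho OH, held in a hydrogen bond to the formyl oxygen, should stay free.

Step 2
Reactants: 3 2,4-bis(benzyloxy)-6-hydroxybenzaldehyde; 4 tert-butyldimethylsilyl chloride
Product: 5 2,4-bis(benzyloxy)-6-(tert-butyldimethylsilyloxy)benzaldehyde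
Conditions: TBSCl, imidazole, DMF, rt
Reagents that add atoms: tert-butyldimethylsilyl chloride (4), CC(C)(C)[Si](C)(C)Cl
Why: Silyl ether formation masks the future O1 with a fluoride-labile group that is orthogonal to the benzyl ethers and should survive organozinc addition, semi-hydrogenation and buffered peracid.

Step 3
Reactants: 5 2,4-bis(benzyloxy)-6-(tert-butyldimethylsilyloxy)benzaldehyde; 6 phenylacetylene
Product: 7 (R)-1-[2,4-bis(benzyloxy)-6-(tert-butyldimethylsilyloxy)phenyl]-3-phenylprop-2-yn-1-ol
Conditions: 6 (3 equiv), Et2Zn (3 equiv), PhMe, reflux; then (R)-BINOL (20 mol%), Ti(OiPr)4 (50 mol%), CH2Cl2, rt; then 5, rt; aq NH4Cl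
Reagents that add atoms: phenylacetylene (6), C#Cc1ccccc1
Why: BINOL–Ti catalysed enantioselective addition of an alkynylzinc to an aromatic aldehyde forms the C4–C3 bond and sets the C4 carbinol, the chiral titanium complex delivering the acetylide to one aldehyde face to give the R alcohol.

Step 4
Reactants: 7 (R)-1-[2,4-bis(benzyloxy)-6-(tert-butyldimethylsilyloxy)phenyl]-3-phenylprop-2-yn-1-ol
Product: 8 (R,Z)-1-[2,4-bis(benzyloxy)-6-(tert-butyldimethylsilyloxy)phenyl]-3-phenylprop-2-en-1-ol
Conditions: H2 (1 atm), Pd/CaCO3 poisoned with Pb(OAc)2 (Lindlar catalyst), quinoline, EtOAc, rt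
Reagents that add atoms: none
Why: Lindlar semi-hydrogenation adds H2 syn to the alkyne and should stop at the Z-alkene without touching the benzyl ethers or the benzylic carbinol; no stereocentre is formed.

Step 5
Reactants: 8 (R,Z)-1-[2,4-bis(benzyloxy)-6-(tert-butyldimethylsilyloxy)phenyl]-3-phenylprop-2-en-1-ol; 9 3-chloroperoxybenzoic acid
Product: 10 (S)-[2,4-bis(benzyloxy)-6-(tert-butyldimethylsilyloxy)phenyl][(2R,3S)-3-phenyloxiran-2-yl]methanol (threo, cis-epoxide)
Conditions: mCPBA (1.2 equiv), NaHCO3, CH2Cl2, −20 to 0 °C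
Reagents that add atoms: 3-chloroperoxybenzoic acid (9), OOC(=O)c1cccc(Cl)c1
Why: Hydroxyl-directed peracid epoxidation of a Z-allylic alcohol, in which A(1,3) strain holds C4–H in the alkene plane so that oxygen is delivered syn to the OH and anti to the aryl group, should give the threo cis-epoxide and thus fix C3 (R) and the benzylic epoxide carbon (S); the NaHCO3 buffer protects the ionisable carbinol.

Step 6
Reactants: 10 (S)-[2,4-bis(benzyloxy)-6-(tert-butyldimethylsilyloxy)phenyl][(2R,3S)-3-phenyloxiran-2-yl]methanol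
Product: 12 (2R,3R,4S)-5,7-bis(benzyloxy)-2-phenylchromane-3,4-diol, via phenolic epoxy carbinol 11 (not isolated)
Conditions: TBAF, AcOH, THF, 0 °C; aqueous wash; then PPTS (10 mol%), CH2Cl2, 0 °C to rt
Reagents that add atoms: none
Why: Buffered fluoride removes the silyl group and frees the phenolic O1 of 11, after which PPTS activates the oxirane and O1 attacks the benzylic carbon C2 from the side opposite the epoxide oxygen (borderline SN2), the epoxide oxygen becoming the 3-OH. The closest known reaction type is the acid-promoted cyclisation of 2-(3-aryloxiranylmethyl)phenols to flavan-3-ols, together with the distal opening of 2,3-epoxy alcohols. Ring C closes in the 6-endo-tet mode in preference to 5-exo-tet attack at C3. C2 is set by inversion of the S epoxide carbon to R while C3 keeps the R configuration installed in step 5, so the cis-epoxide translates into the 2,3-cis flavan; C4 is carried through unchanged (3,4-trans) and its configuration is of no consequence later. The step needs regioselectivity (C2 against C3) and chemoselectivity (epoxide opening against ionisation at C4): the phenyl group stabilises positive charge at C2, the electron-withdrawing carbinol carbon C4 next to C3 retards attack there, and the weak acid together with the β-oxygen should keep the 4-OH in place, a reversible ionisation touching only the irrelevant C4 configuration.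

Step 7
Reactants: 12 (2R,3R,4S)-5,7-bis(benzyloxy)-2-phenylchromane-3,4-diol (part of the material)
Product: 13 (2R,3R)-5,7-bis(benzyloxy)-2-phenylchroman-3-ol
Conditions: Et3SiH (10 equiv), TFA (2 equiv), CH2Cl2, −40 to 0 °C, slow addition of 12 at high dilution
Reagents that add atoms: none
Why: Ionic hydrogenation of the 2,4,6-trioxygenated benzylic alcohol proceeds through the C4 carbocation, which the large excess of silane should capture faster than another arene can, leaving C2 and C3 untouched.

Step 8
Reactants: 12 (2R,3R,4S)-5,7-bis(benzyloxy)-2-phenylchromane-3,4-diol; 13 (2R,3R)-5,7-bis(benzyloxy)-2-phenylchroman-3-ol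
Product: 14 (2R,3R,4R)-5,7-bis(benzyloxy)-4-[(2R,3R)-5,7-bis(benzyloxy)-3-hydroxy-2-phenylchroman-8-yl]-2-phenylchroman-3-ol
Conditions: 13 (3 equiv), BF3·OEt2 (0.5 equiv), 4 Å MS, CH2Cl2, −78 to −20 °C; excess 13 recovered
Reagents that add atoms: none
Why: Lewis acid promoted Friedel–Crafts alkylation of the flavan-3,4-diol type, in which 12 ionises at C4 to the cation stabilised by ring A and C8 of 13 (less hindered than C6 between two benzyloxy groups) attacks anti to the quasi-axial 3-OH, should give the 3,4-trans (4R) C4–C8' bond, the excess of 13 limiting oligomerisation.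

Step 9
Reactants: 14 (2R,3R,4R)-5,7-bis(benzyloxy)-4-[(2R,3R)-5,7-bis(benzyloxy)-3-hydroxy-2-phenylchroman-8-yl]-2-phenylchroman-3-ol
Product: 15 (2R,3R,4R)-2-phenyl-4-[(2R,3R)-3,5,7-trihydroxy-2-phenylchroman-8-yl]chromane-3,5,7-triol
Conditions: H2 (1 atm), Pd(OH)2/C, THF/MeOH, rt
Reagents that add atoms: none
Why: Catalytic hydrogenolysis should cleave the four benzyl ethers under neutral conditions that leave the acid-labile interflavan bond and all five stereocentres intact.

**Compound list**

1 | 2,4,6-trihydroxybenzaldehyde | O=Cc1c(O)cc(O)cc1O | starting material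
2 | benzyl bromide | BrCc1ccccc1 | starting material
3 | 2,4-bis(benzyloxy)-6-hydroxybenzaldehyde | O=Cc1c(O)cc(OCc2ccccc2)cc1OCc1ccccc1 | intermediate
4 | tert-butyldimethylsilyl chloride | CC(C)(C)[Si](C)(C)Cl | starting material
5 | 2,4-bis(benzyloxy)-6-(tert-butyldimethylsilyloxy)benzaldehyde | O=Cc1c(O[Si](C)(C)C(C)(C)C)cc(OCc2ccccc2)cc1OCc1ccccc1 | intermediate
6 | phenylacetylene | C#Cc1ccccc1 | starting material
7 | (R)-1-[2,4-bis(benzyloxy)-6-(tert-butyldimethylsilyloxy)phenyl]-3-phenylprop-2-yn-1-ol | O[C@H](C#Cc1ccccc1)c1c(O[Si](C)(C)C(C)(C)C)cc(OCc2ccccc2)cc1OCc1ccccc1 | intermediate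
8 | (R,Z)-1-[2,4-bis(benzyloxy)-6-(tert-butyldimethylsilyloxy)phenyl]-3-phenylprop-2-en-1-ol | O[C@H](/C=C\c1ccccc1)c1c(O[Si](C)(C)C(C)(C)C)cc(OCc2ccccc2)cc1OCc1ccccc1 | intermediate
9 | 3-chloroperoxybenzoic acid | OOC(=O)c1cccc(Cl)c1 | starting material
10 | (S)-[2,4-bis(benzyloxy)-6-(tert-butyldimethylsilyloxy)phenyl][(2R,3S)-3-phenyloxiran-2-yl]methanol | O[C@H]([C@H]1O[C@H]1c1ccccc1)c1c(O[Si](C)(C)C(C)(C)C)cc(OCc2ccccc2)cc1OCc1ccccc1 | intermediate
11 | (S)-[2,4-bis(benzyloxy)-6-hydroxyphenyl][(2R,3S)-3-phenyloxiran-2-yl]methanol (not isolated) | O[C@H]([C@H]1O[C@H]1c1ccccc1)c1c(O)cc(OCc2ccccc2)cc1OCc1ccccc1 | intermediate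
12 | (2R,3R,4S)-5,7-bis(benzyloxy)-2-phenylchromane-3,4-diol (2,3-cis, 3,4-trans) | C(Oc1cc(OCc2ccccc2)c2c(c1)O[C@H](c1ccccc1)[C@H](O)[C@H]2O)c1ccccc1 | intermediate
13 | (2R,3R)-5,7-bis(benzyloxy)-2-phenylchroman-3-ol | C(Oc1cc(OCc2ccccc2)c2c(c1)O[C@H](c1ccccc1)[C@H](O)C2)c1ccccc1 | intermediate
14 | (2R,3R,4R)-5,7-bis(benzyloxy)-4-[(2R,3R)-5,7-bis(benzyloxy)-3-hydroxy-2-phenylchroman-8-yl]-2-phenylchroman-3-ol | C(Oc1cc(OCc3ccccc3)c2c(c1)O[C@H](c1ccccc1)[C@H](O)[C@H]2c1c(OCc3ccccc3)cc(OCc3ccccc3)c2c1O[C@H](c1ccccc1)[C@H](O)C2)c1ccccc1 | intermediate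
15 | (2R,3R,4R)-2-phenyl-4-[(2R,3R)-3,5,7-trihydroxy-2-phenylchroman-8-yl]chromane-3,5,7-triol | Oc1cc(O)c2c(c1)O[C@H](c1ccccc1)[C@H](O)[C@H]2c1c(O)cc(O)c2c1O[C@H](c1ccccc1)[C@H](O)C2 | target

**Step count and risks**

Total steps: 9. Longest linear sequence: 9 steps (1, 3, 5, 7, 8, 10, 12, 13, 14, 15).

Steps most likely to fail:

1. Step 6. The phenol may close at C3 in the 5-exo mode, or the free phenol may ionise at the C4 carbinol (quinone methide formation followed by oligomerisation) faster than the epoxide opens. The fallback sets out from 10 and closes the ring at the ketone oxidation level, where C4 cannot ionise and the carbonyl directs the nucleophile to the β-carbon. Oxidation of 10 with Dess–Martin periodinane and NaHCO3 in CH2Cl2 should give the cis-epoxy ketone F1. Desilylation with TBAF and AcOH frees the phenolic epoxy ketone F2 (not isolated), which should cyclise by attack of O1 at C2 with inversion, the known closure of 2'-hydroxychalcone epoxides to dihydroflavonols, to the 2,3-cis dihydroflavonol F3. Luche reduction (NaBH4, CeCl3·7H2O, MeOH/THF, −78 °C), fast enough to forestall epimerisation, should give mainly the 3,4-cis diol F4, the C4 epimer of 12. F4 takes the place of 12 in steps 7 and 8, so the route is rejoined at 13 and 14.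

2. Step 5. The doubly activated carbinol may ionise or undergo allylic transposition under the peracid, the electron-rich arene may be oxidised, or the face selectivity may be insufficient. The fallback sets out from 8 and replaces substrate control by catalyst control on a masked carbinol. Silylation (TBSOTf, 2,6-lutidine, CH2Cl2, −78 °C) gives the O-TBS ether of 8, F5. Jacobsen epoxidation under non-acidic low-temperature conditions ((S,S)-N,N'-bis(3,5-di-tert-butylsalicylidene)-1,2-cyclohexanediaminomanganese chloride, (salen)MnCl, NMO, mCPBA, CH2Cl2, −78 °C; antipode chosen by analogy with indene and cis-β-methylstyrene) should give the O-TBS ether of 10, F6. TBAF (2.2 equiv) with AcOH removes both silyl groups to give 11, which is cyclised as in step 6, so the route is rejoined at 12.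

3. Step 3. The hindered, electron-rich 2,6-dioxygenated aldehyde may react sluggishly or with poor enantioface discrimination. The fallback sets out from 5 and moves the asymmetric event from C–C bond formation to ketone reduction. Addition of lithium phenylacetylide (from 6 and n-BuLi, THF, −78 °C) gives the racemic carbinol F7. Oxidation with MnO2 in CH2Cl2 gives the ynone F8. Corey–Bakshi–Shibata reduction ((S)-B-methyl oxazaborolidine, catecholborane, PhMe, −78 °C; aryl as the large and alkynyl as the small group) should give the R carbinol, so the route is rejoined at 7.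

**Further compounds**

F1 | step 6 | [2,4-bis(benzyloxy)-6-(tert-butyldimethylsilyloxy)phenyl][(2S,3S)-3-phenyloxiran-2-yl]methanone | O=C([C@H]1O[C@H]1c1ccccc1)c1c(O[Si](C)(C)C(C)(C)C)cc(OCc2ccccc2)cc1OCc1ccccc1
F2 | step 6 | [2,4-bis(benzyloxy)-6-hydroxyphenyl][(2S,3S)-3-phenyloxiran-2-yl]methanone | O=C([C@H]1O[C@H]1c1ccccc1)c1c(O)cc(OCc2ccccc2)cc1OCc1ccccc1
F3 | step 6 | (2R,3S)-5,7-bis(benzyloxy)-3-hydroxy-2-phenylchroman-4-one | C(Oc1cc(OCc2ccccc2)c2c(c1)O[C@H](c1ccccc1)[C@H](O)C2=O)c1ccccc1
F4 | step 6 | (2R,3R,4R)-5,7-bis(benzyloxy)-2-phenylchromane-3,4-diol | C(Oc1cc(OCc2ccccc2)c2c(c1)O[C@H](c1ccccc1)[C@H](O)[C@@H]2O)c1ccccc1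
F5 | step 5 | O-tert-butyldimethylsilyl ether of 8 | CC(C)(C)[Si](C)(C)O[C@H](/C=C\c1ccccc1)c1c(O[Si](C)(C)C(C)(C)C)cc(OCc2ccccc2)cc1OCc1ccccc1
F6 | step 5 | O-tert-butyldimethylsilyl ether of 10 | CC(C)(C)[Si](C)(C)O[C@H]([C@H]1O[C@H]1c1ccccc1)c1c(O[Si](C)(C)C(C)(C)C)cc(OCc2ccccc2)cc1OCc1ccccc1
F7 | step 3 | racemic 1-[2,4-bis(benzyloxy)-6-(tert-butyldimethylsilyloxy)phenyl]-3-phenylprop-2-yn-1-ol | OC(C#Cc1ccccc1)c1c(O[Si](C)(C)C(C)(C)C)cc(OCc2ccccc2)cc1OCc1ccccc1
F8 | step 3 | 1-[2,4-bis(benzyloxy)-6-(tert-butyldimethylsilyloxy)phenyl]-3-phenylprop-2-yn-1-one | O=C(C#Cc1ccccc1)c1c(O[Si](C)(C)C(C)(C)C)cc(OCc2ccccc2)cc1OCc1ccccc1
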